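The readings stem from a simulated flask for substances that don't exist; the scatter is artificial.

Minutes per charge is the unit for this flask, where a solid feeds a solution. The new flask holds the Q charge of the midnight run and twice its X.

| setting | midnight | flask |
|---|---|---|
| Q | 17 mM | 17 mM |
| X | 0.85 mM | 1.70 mM |
| remark | run made earlier |  |
| time |  | 50 min |

midnight run (percent of the Q charged)

| time / min | Q / % | E / % |
|---|---|---|
| 0.417 | 98.2 | 0 |
| 1.00 | 96.2 | 0.5 |
| 2.00 | 92.2 | 0.5 |
| 5.00 | 81.8 | 2.5 |

(each reading ± 0.3 percentage points)

- X is the free proton; pH is minus the decimal logarithm of its molar concentration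
- solid, in amounts per volume of the solution: Q
- the analysis behind the earlier runs scatters by 0.3 percentage points, standard deviation
- at the start none of Q is in solution
- what has only dissolved of Q counts as not reacted

- part of the Q that has reacted (what has only dissolved counts as not reacted) at 50 min
- pH of the solution at 50 min

Use a bench rule: hold the early pace of the solid steady and divide the charge by it. The midnight run lost 18.2% of its Q by 5.00 min, which gives 27.5 min for the clearing time t_c, the minutes one charge of solid needs at that pace. Read that loss as dissolved, with E reading 2.5%. Now assume E forms first order in dissolved Q and in X, with X handed back, so that pH holds at its charged value. This single E reading, with its scatter of 0.3 percentage points, gives the dissolved pool of the new flask a rough lifetime τ of 9.10 min.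

In the new flask, τ is shorter than t_c, so I reckon that the pool keeps up and the solid's feed is the rate-limiting step. The rule ends at t_c, and the asked time is 1.82 clearing times. In my reckoning the feed stops past t_c and control passes to the pool, which decays with τ. My reckoning gives 97.3% reacted.

The forecast, holding that “The Q column falls first-order”, gives 79% and pH 2.77, a conversion below mine. The flask gives 97.9% and pH 2.77.

    D + X → Z + X + E (k = 0.830 L mol⁻¹ s⁻¹)
    Z ⇌ G + X, settled at all times (K = 1.00 × 10⁻⁷ M)
    D → Z + E (k = 1.30 × 10⁻⁴ s⁻¹)
    Z → L (k = 0.00390 s⁻¹)
    Q ⇌ D, rate k5*(cs5 - [D]) while solid is left; crystals form when [D] > cs5 (solubility = 9.30 mM, k = 0.00130 s⁻¹)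
    2 D → J (k = 0.210 L mol⁻¹ s⁻¹)

At 50.0 min the flask holds Q 0% and dissolved Q, named D, 2.14%. At the pace of a t_c of 27.5 min, the neighbour flask stopped at 12 min should keep 56.4% as Q, and it holds 60.4%.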